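**Strategy.** Ring C (O1–C2–C3–C4–C4a–C8a) is disconnected at O1–C2 and C3–C4. O1 and C4 sit on adjacent carbons of ring A, so ring A with both atoms is a salicylaldehyde, and C2–C3 with ring B is a 1-arylvinyl unit. In the key step a Petasis-type condensation of 2-hydroxy-4-silyloxybenzaldehyde with the ring B/D 1-arylvinyl pinacol boronate transfers the boron-bearing carbon to the aldehyde carbon (C3–C4); the resulting ortho-quinone methide, supported by O1 and the para 7-oxygen, electrocyclises (O1–C2) to an isoflav-3-ene. Reagent-controlled syn hydroboration then sets the trans C3/C4 stereocenters; the ring D carbinol comes from a Jacobsen epoxidation.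

Key step: step 9

Remark: isoflavan numbering is used (ring A = fused benzene, ring B = aryl on C3, ring C = the oxygen heterocycle, ring D = the dimethylpyran fused to ring B, chroman locants inside the B/D unit). The facial sense of monoisopinocampheylborane is assumed to follow that known for 1-arylcycloalkenes; if it proves opposite, the reagent from (+)-α-pinene is used instead.

**Step 1**
Reactants: 1 2,4-dihydroxyacetophenone; 2 3-methylbut-2-enal
Product: 4 1-(5-hydroxy-2,2-dimethyl-2H-chromen-6-yl)ethanone, via dienone 3 (not isolated)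
Conditions: pyridine, 140 °C, sealed tube
Reagents that add atoms: none
Why: Aldol-type condensation of the enal at the carbon between the two hydroxyls gives dienone 3, whose oxa-6π electrocyclization closes the dimethylpyran onto the free 4-OH because the 2-OH is hydrogen-bonded to the acetyl group, so the angular 5-hydroxy-6-acetyl chromene should form regioselectively (chromenylation).

**Step 2**
Reactants: 4 1-(5-hydroxy-2,2-dimethyl-2H-chromen-6-yl)ethanone
Product: 5 1-(5-benzyloxy-2,2-dimethyl-2H-chromen-6-yl)ethanone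
Conditions: BnBr, K2CO3, DMF, 70 °C
Reagents that add atoms: benzyl bromide, BrCc1ccccc1
Why: Williamson etherification of the chelated phenol masks it against hypochlorite in the following epoxidation.

**Step 3**
Reactants: 5 1-(5-benzyloxy-2,2-dimethyl-2H-chromen-6-yl)ethanone
Product: 6 1-[(3R,4R)-5-benzyloxy-3,4-epoxy-2,2-dimethylchroman-6-yl]ethanone
Conditions: (R,R)-(salen)MnCl [(R,R)-N,N'-bis(3,5-di-tert-butylsalicylidene)-1,2-cyclohexanediamine complex of trivalent manganese, 4 mol%], aq. NaOCl (pH 11.3), 4-phenylpyridine N-oxide, CH2Cl2, 0 °C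
Reagents that add atoms: sodium hypochlorite, [Na+].[O-]Cl
Why: Jacobsen epoxidation of a cis-disubstituted 2,2-dimethylchromene, the best substrate class for this catalyst, should deliver oxygen to one enantioface under control of the (R,R)-salen ligand and so fix the ring D carbinol carbon as R.

**Step 4**
Reactants: 6 1-[(3R,4R)-5-benzyloxy-3,4-epoxy-2,2-dimethylchroman-6-yl]ethanone
Product: 7 1-[(3R)-3,5-dihydroxy-2,2-dimethylchroman-6-yl]ethanone
Conditions: H2 (1 atm), 10% Pd/C, EtOAc, rt
Reagents that add atoms: none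
Why: Hydrogenolysis should cleave the benzyl ether and, regioselectively, the benzylic C4–O bond of the epoxide while leaving the C3–O bond and its configuration untouched, and the hydrogen-bonded ortho-hydroxyaryl ketone is expected to resist reduction under neutral conditions.

**Step 5**
Reactants: 7 1-[(3R)-3,5-dihydroxy-2,2-dimethylchroman-6-yl]ethanone
Product: 8 1-[(3R)-2,2-dimethyl-3,5-bis(triisopropylsilyloxy)chroman-6-yl]ethanone
Conditions: TIPSOTf (2.5 equiv), 2,6-lutidine, CH2Cl2, 0 °C to rt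
Reagents that add atoms: triisopropylsilyl trifluoromethanesulfonate, CC(C)[Si](OS(=O)(=O)C(F)(F)F)(C(C)C)C(C)C
Why: Silyl triflate silylation protects the phenol and the hindered secondary alcohol in one operation as fluoride-labile ethers whose bulk should also suppress oxygen-to-oxygen silyl migration in the enolate of the next step.

**Step 6**
Reactants: 8 1-[(3R)-2,2-dimethyl-3,5-bis(triisopropylsilyloxy)chroman-6-yl]ethanone
Product: 10 1-[(3R)-2,2-dimethyl-3,5-bis(triisopropylsilyloxy)chroman-6-yl]vinyl trifluoromethanesulfonate, via potassium enolate 9 (not isolated)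
Conditions: KHMDS, THF, −78 °C; PhNTf2, −78 to 0 °C; chromatography on Et3N-deactivated silica
Reagents that add atoms: N-phenylbis(trifluoromethanesulfonimide), O=S(=O)(N(c1ccccc1)S(=O)(=O)C(F)(F)F)C(F)(F)F
Why: Kinetic deprotonation of the only enolisable position, the acetyl methyl group, and O-sulfonylation of enolate 9 give the 1-arylvinyl triflate (enol triflate formation).

**Step 7**
Reactants: 10 1-[(3R)-2,2-dimethyl-3,5-bis(triisopropylsilyloxy)chroman-6-yl]vinyl trifluoromethanesulfonate
Product: 11 2-{1-[(3R)-2,2-dimethyl-3,5-bis(triisopropylsilyloxy)chroman-6-yl]vinyl}-4,4,5,5-tetramethyl-1,3,2-dioxaborolane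
Conditions: B2pin2, PdCl2(PPh3)2 (3 mol%), PPh3, KOPh, toluene, 50 °C
Reagents that add atoms: bis(pinacolato)diboron, CC1(C)OB(OC1(C)C)B1OC(C)(C)C(C)(C)O1
Why: Miyaura borylation, in which oxidative addition of the alkenyl triflate to zerovalent palladium, phenoxide-assisted transmetalation with the diboron and reductive elimination give the 1-arylvinyl boronate without touching the silyl ethers.

**Step 8**
Reactants: 12 2,4-dihydroxybenzaldehyde
Product: 13 2-hydroxy-4-(triisopropylsilyloxy)benzaldehyde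
Conditions: TIPSCl (1.05 equiv), imidazole, CH2Cl2, 0 °C
Reagents that add atoms: chlorotriisopropylsilane, CC(C)[Si](Cl)(C(C)C)C(C)C
Why: The 4-OH is silylated selectively because the 2-OH is hydrogen-bonded to the formyl group, which leaves the ortho-hydroxy aldehyde unit needed for the annulation.

**Step 9**
Reactants: 11 2-{1-[(3R)-2,2-dimethyl-3,5-bis(triisopropylsilyloxy)chroman-6-yl]vinyl}-4,4,5,5-tetramethyl-1,3,2-dioxaborolane; 13 2-hydroxy-4-(triisopropylsilyloxy)benzaldehyde
Product: 16 3-[(3R)-2,2-dimethyl-3,5-bis(triisopropylsilyloxy)chroman-6-yl]-7-(triisopropylsilyloxy)-2H-chromene, via aminophenol 14 (not isolated), via ortho-quinone methide 15 (not isolated)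
Conditions: Bn2NH (1.0 equiv), 1,4-dioxane, 90 °C
Reagents that add atoms: none
Why: This is the amine-mediated Petasis (borono-Mannich) synthesis of 2H-chromenes from salicylaldehydes and alkenylboron compounds, followed in the same flask by elimination and oxa-6π electrocyclization. Dibenzylamine condenses with 13 to an iminium phenoxide whose phenolic oxygen binds the boron of 11, and the resulting boronate transfers the 1-arylvinyl group intramolecularly to the iminium carbon, forming C3–C4 in aminophenol 14. On heating, 14 expels dibenzylamine with assistance from O1 (ortho) and the 7-silyloxy group (para) to give the 1-oxatriene 15, which closes ring C by thermal disrotatory 6π electrocyclization, forming O1–C2 and restoring the aromaticity of ring A. No stereocenter is created, since C3 and C4 emerge as the trisubstituted alkene that step 10 converts into both stereocenters. The step needs alkenyl transfer to outrun protodeboronation of the electron-rich boronate; regiochemistry is secured because only the boron-bearing carbon can be delivered to C4 and only the CH2 terminus lies within reach of O1, while the 2'-oxygen of ring B is silylated and cannot compete.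

**Step 10**
Reactants: 16 3-[(3R)-2,2-dimethyl-3,5-bis(triisopropylsilyloxy)chroman-6-yl]-7-(triisopropylsilyloxy)-2H-chromene
Product: 18 (3R,4S)-3-[(3R)-2,2-dimethyl-3,5-bis(triisopropylsilyloxy)chroman-6-yl]-7-(triisopropylsilyloxy)chroman-4-ol, via dialkylborane 17 (not isolated)
Conditions: IpcBH2 (monoisopinocampheylborane prepared from (−)-α-pinene), THF, −25 to 0 °C; then aq. NaOH, 30% H2O2, 0 °C
Reagents that add atoms: hydrogen peroxide, OO
Why: Concerted syn addition of H–B across the trisubstituted styrenic alkene places boron at the less substituted C4 and hydrogen at C3 on the same face, so oxidation with retention should give the trans 3-aryl-4-ol, with the face chosen by the isopinocampheyl group and any minor face isomer being a separable diastereomer because of the ring D stereocenter (asymmetric hydroboration–oxidation).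

**Step 11**
Reactants: 18 (3R,4S)-3-[(3R)-2,2-dimethyl-3,5-bis(triisopropylsilyloxy)chroman-6-yl]-7-(triisopropylsilyloxy)chroman-4-ol
Product: 19 (3R,4S)-3-[(3R)-3,5-dihydroxy-2,2-dimethylchroman-6-yl]chroman-4,7-diol
Conditions: TBAF/AcOH (1:1, excess), THF, 0 °C to rt; neutral work-up
Reagents that add atoms: none
Why: Fluoride cleaves all three silicon–oxygen bonds under buffered, near-neutral conditions, which avoids acid-promoted ionisation of the para-hydroxybenzylic C4–OH and its capture by the 2'-OH (global desilylation).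

**Compound list**
1 | 2,4-dihydroxyacetophenone | CC(=O)c1ccc(O)cc1O | starting material
2 | 3-methylbut-2-enal | CC(C)=CC=O | starting material
3 | dienone (ortho-quinone methide) from condensation of 1 and 2 | CC(=O)C1=C(O)C(=CC=C(C)C)C(=O)C=C1 | intermediate
4 | 1-(5-hydroxy-2,2-dimethyl-2H-chromen-6-yl)ethanone | CC(=O)c1ccc2OC(C)(C)C=Cc2c1O | intermediate
5 | 1-(5-benzyloxy-2,2-dimethyl-2H-chromen-6-yl)ethanone | CC(=O)c1ccc2OC(C)(C)C=Cc2c1OCc1ccccc1 | intermediate
6 | 1-[(3R,4R)-5-benzyloxy-3,4-epoxy-2,2-dimethylchroman-6-yl]ethanone | CC(=O)c1ccc2OC(C)(C)[C@@H]3O[C@@H]3c2c1OCc1ccccc1 | intermediate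
7 | 1-[(3R)-3,5-dihydroxy-2,2-dimethylchroman-6-yl]ethanone | CC(=O)c1ccc2OC(C)(C)[C@H](O)Cc2c1O | intermediate
8 | 1-[(3R)-2,2-dimethyl-3,5-bis(triisopropylsilyloxy)chroman-6-yl]ethanone | CC(=O)c1ccc2OC(C)(C)[C@H](O[Si](C(C)C)(C(C)C)C(C)C)Cc2c1O[Si](C(C)C)(C(C)C)C(C)C | intermediate
9 | potassium enolate of 8 | [K+].[O-]C(=C)c1ccc2OC(C)(C)[C@H](O[Si](C(C)C)(C(C)C)C(C)C)Cc2c1O[Si](C(C)C)(C(C)C)C(C)C | intermediate
10 | 1-[(3R)-2,2-dimethyl-3,5-bis(triisopropylsilyloxy)chroman-6-yl]vinyl trifluoromethanesulfonate | C=C(OS(=O)(=O)C(F)(F)F)c1ccc2OC(C)(C)[C@H](O[Si](C(C)C)(C(C)C)C(C)C)Cc2c1O[Si](C(C)C)(C(C)C)C(C)C | intermediate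
11 | 2-{1-[(3R)-2,2-dimethyl-3,5-bis(triisopropylsilyloxy)chroman-6-yl]vinyl}-4,4,5,5-tetramethyl-1,3,2-dioxaborolane | C=C(B1OC(C)(C)C(C)(C)O1)c1ccc2OC(C)(C)[C@H](O[Si](C(C)C)(C(C)C)C(C)C)Cc2c1O[Si](C(C)C)(C(C)C)C(C)C | intermediate
12 | 2,4-dihydroxybenzaldehyde | O=Cc1ccc(O)cc1O | starting material
13 | 2-hydroxy-4-(triisopropylsilyloxy)benzaldehyde | O=Cc1ccc(O[Si](C(C)C)(C(C)C)C(C)C)cc1O | intermediate
14 | 2-[1-(dibenzylamino)-2-aryl-prop-2-enyl]-5-(triisopropylsilyloxy)phenol (aryl = ring B/D unit of 11; mixture at the amine-bearing carbon) | C=C(C(N(Cc1ccccc1)Cc1ccccc1)c1ccc(O[Si](C(C)C)(C(C)C)C(C)C)cc1O)c1ccc2OC(C)(C)[C@H](O[Si](C(C)C)(C(C)C)C(C)C)Cc2c1O[Si](C(C)C)(C(C)C)C(C)C | intermediate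
15 | 6-(2-aryl-allylidene)-3-(triisopropylsilyloxy)cyclohexa-2,4-dienone (ortho-quinone methide) | C=C(C=C1C=CC(O[Si](C(C)C)(C(C)C)C(C)C)=CC1=O)c1ccc2OC(C)(C)[C@H](O[Si](C(C)C)(C(C)C)C(C)C)Cc2c1O[Si](C(C)C)(C(C)C)C(C)C | intermediate
16 | 3-[(3R)-2,2-dimethyl-3,5-bis(triisopropylsilyloxy)chroman-6-yl]-7-(triisopropylsilyloxy)-2H-chromene | C1(c2ccc3OC(C)(C)[C@H](O[Si](C(C)C)(C(C)C)C(C)C)Cc3c2O[Si](C(C)C)(C(C)C)C(C)C)=Cc2ccc(O[Si](C(C)C)(C(C)C)C(C)C)cc2OC1 | intermediate
17 | isopinocampheyl[(3R,4S)-3-aryl-7-(triisopropylsilyloxy)chroman-4-yl]borane | C[C@H]1[C@@H]2C[C@@H](C2(C)C)C[C@@H]1B[C@@H]1c2ccc(O[Si](C(C)C)(C(C)C)C(C)C)cc2OC[C@H]1c1ccc2OC(C)(C)[C@H](O[Si](C(C)C)(C(C)C)C(C)C)Cc2c1O[Si](C(C)C)(C(C)C)C(C)C | intermediate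
18 | (3R,4S)-3-[(3R)-2,2-dimethyl-3,5-bis(triisopropylsilyloxy)chroman-6-yl]-7-(triisopropylsilyloxy)chroman-4-ol | CC1(C)Oc2ccc([C@@H]3COc4cc(O[Si](C(C)C)(C(C)C)C(C)C)ccc4[C@H]3O)c(O[Si](C(C)C)(C(C)C)C(C)C)c2C[C@H]1O[Si](C(C)C)(C(C)C)C(C)C | intermediate
19 | (3R,4S)-3-[(3R)-3,5-dihydroxy-2,2-dimethylchroman-6-yl]chroman-4,7-diol | CC1(C)Oc2ccc([C@@H]3COc4cc(O)ccc4[C@H]3O)c(O)c2C[C@H]1O | target

**Step count.** Total 11 steps; longest linear sequence 10 steps (steps 1–7 and 9–11; step 8 is a one-step branch).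

**Steps most likely to fail, with fallbacks**

Step 9. The transfer of the hindered 1-arylvinyl group from a pinacol boronate to the iminium carbon may be slow, so that protodeboronation of the electron-rich boronate or stalling before amine elimination takes over. The fallback sets out from enol triflate 10 and aldehyde 13 and forms the two bonds in separate operations. A Nozaki–Hiyama–Kishi coupling (CrCl2 in excess, divalent chromium, with catalytic NiCl2, DMF, rt) should give the ortho-hydroxybenzylic allylic alcohol F1 and so the C3–C4 bond. Heating F1 in toluene at 80–100 °C should dehydrate it to ortho-quinone methide 15, which electrocyclises to isoflavene 16, where the route is rejoined.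

Step 10. Facial discrimination by the chiral borane may be poor, or addition to the alkene flanked by the ortho-silyloxyaryl group may be slow. The fallback sets out from 16 and returns at 18. Hydroboration with BH3·SMe2 and oxidation should give the trans alcohol as a mixture of 18 and its (3S,4R) diastereomer F2. Dess–Martin oxidation of the mixture gives the isoflavanone F3, which is configurationally labile at C3. Transfer hydrogenation under dynamic kinetic resolution (RuCl(p-cymene)[(R,R)-TsDPEN], HCO2H/Et3N) is expected to give the cis (3R,4R) alcohol F4. Mitsunobu inversion at C4 with 4-nitrobenzoic acid (PPh3, DIAD) gives the (3R,4S) 4-nitrobenzoate F5, and methanolysis (K2CO3, MeOH, 0 °C) returns 18.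

Step 6. The electron-rich 1-arylvinyl triflate may ionise or hydrolyse during formation or isolation, or a silyl group may migrate in the enolate. The fallback sets out from ketone 8 and returns at boronate 11, bypassing 10. Condensation with 2,4,6-triisopropylbenzenesulfonyl hydrazide gives the hydrazone F6. A Shapiro reaction (n-BuLi, THF, −78 to 0 °C) generates the 1-arylvinyllithium, which is trapped with 2-isopropoxy-4,4,5,5-tetramethyl-1,3,2-dioxaborolane to give 11.

**Further compounds**
F1 | step 9 | 2-{1-hydroxy-2-[(3R)-2,2-dimethyl-3,5-bis(triisopropylsilyloxy)chroman-6-yl]prop-2-enyl}-5-(triisopropylsilyloxy)phenol (carbinol epimers) | C=C(C(O)c1ccc(O[Si](C(C)C)(C(C)C)C(C)C)cc1O)c1ccc2OC(C)(C)[C@H](O[Si](C(C)C)(C(C)C)C(C)C)Cc2c1O[Si](C(C)C)(C(C)C)C(C)C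
F2 | step 10 | (3S,4R)-3-[(3R)-2,2-dimethyl-3,5-bis(triisopropylsilyloxy)chroman-6-yl]-7-(triisopropylsilyloxy)chroman-4-ol | CC1(C)Oc2ccc([C@H]3COc4cc(O[Si](C(C)C)(C(C)C)C(C)C)ccc4[C@@H]3O)c(O[Si](C(C)C)(C(C)C)C(C)C)c2C[C@H]1O[Si](C(C)C)(C(C)C)C(C)C
F3 | step 10 | 3-[(3R)-2,2-dimethyl-3,5-bis(triisopropylsilyloxy)chroman-6-yl]-7-(triisopropylsilyloxy)chroman-4-one (C3 epimers in equilibrium) | CC1(C)Oc2ccc(C3COc4cc(O[Si](C(C)C)(C(C)C)C(C)C)ccc4C3=O)c(O[Si](C(C)C)(C(C)C)C(C)C)c2C[C@H]1O[Si](C(C)C)(C(C)C)C(C)C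
F4 | step 10 | (3R,4R)-3-[(3R)-2,2-dimethyl-3,5-bis(triisopropylsilyloxy)chroman-6-yl]-7-(triisopropylsilyloxy)chroman-4-ol | CC1(C)Oc2ccc([C@@H]3COc4cc(O[Si](C(C)C)(C(C)C)C(C)C)ccc4[C@@H]3O)c(O[Si](C(C)C)(C(C)C)C(C)C)c2C[C@H]1O[Si](C(C)C)(C(C)C)C(C)C
F5 | step 10 | (3R,4S)-3-[(3R)-2,2-dimethyl-3,5-bis(triisopropylsilyloxy)chroman-6-yl]-7-(triisopropylsilyloxy)chroman-4-yl 4-nitrobenzoate | CC1(C)Oc2ccc([C@@H]3COc4cc(O[Si](C(C)C)(C(C)C)C(C)C)ccc4[C@H]3OC(=O)c5ccc(cc5)[N+](=O)[O-])c(O[Si](C(C)C)(C(C)C)C(C)C)c2C[C@H]1O[Si](C(C)C)(C(C)C)C(C)C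
F6 | step 6 | 2,4,6-triisopropylbenzenesulfonyl hydrazone of ketone 8 | CC(=NNS(=O)(=O)c1c(C(C)C)cc(C(C)C)cc1C(C)C)c1ccc2OC(C)(C)[C@H](O[Si](C(C)C)(C(C)C)C(C)C)Cc2c1O[Si](C(C)C)(C(C)C)C(C)C
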